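Retrosynthesis: the C1 hydroxyl of ring A is masked as its methyl ether. The two neighbouring ring B bonds, C1'–O (diaryl ether) and C2'–Br, are then cut together to give a ring A phenoxide, benzyne and a Br+ source. Last, the two ring A C–Br bonds ortho and para to that phenoxide oxygen are cut back to 3-bromo-2-methoxyphenol.
Enabling feature: ring B carries only the ether oxygen on C1' and a bromine on the adjacent C2'. This vicinal O/Br pair maps onto the two carbons of the benzyne triple bond (nucleophile on one, electrophile on the other). On ring A the carbons ortho (C–OMe, C–Br) and para (C–Br) to the nucleophilic oxygen are all occupied, so only oxygen can bond.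
Forward order: both benzene rings are purchased intact and no ring is formed. Ring A is dibrominated, converted into its dry caesium salt, joined through oxygen to ring B with simultaneous bromination of C2', and finally demethylated.
Stereochemistry: the target has no stereocentre, stereogenic axis or stereogenic double bond, so nothing has to be set.

Key step: step 3

Remark: the three purchased compounds (3-bromo-2-methoxyphenol, 2-(trimethylsilyl)phenyl triflate, 1,2-dibromo-1,1,2,2-tetrachloroethane) are taken as catalogue items. The target SMILES places OH on C1, Br on C2, C3 and C5, H on C4 and the aryloxy group on C6, that is 2,3,5-tribromo-6-(2-bromophenoxy)phenol.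

Step 1
Reactants: 1 3-bromo-2-methoxyphenol
Product: 2 3,4,6-tribromo-2-methoxyphenol
Conditions: Br2 (2.05 equiv), AcOH, 15 °C to rt
Reagents that add atoms: bromine, BrBr
Why: Electrophilic aromatic bromination is steered by the free OH, the strongest donor on the ring, to its open ortho (C6) and para (C4) carbons, while the methoxy group, twisted out of conjugation by its two neighbours, cannot direct attack to C5, which ends up between two bromines and should resist a third substitution.

Step 2
Reactants: 2 3,4,6-tribromo-2-methoxyphenol
Product: 3 caesium 3,4,6-tribromo-2-methoxyphenoxide
Conditions: CsOH·H2O (1.0 equiv), MeOH, rt; evaporation, toluene azeotrope, 50 °C under high vacuum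
Reagents that add atoms: caesium hydroxide monohydrate, O.[OH-].[Cs+]
Why: This is plain acid–base salt formation, since the tribrominated guaiacol is far more acidic than water or methanol, so one equivalent of hydroxide should deprotonate it fully and the water formed leaves with the toluene azeotrope.

Step 3
Reactants: 3 caesium 3,4,6-tribromo-2-methoxyphenoxide; 4 2-(trimethylsilyl)phenyl trifluoromethanesulfonate; 5 1,2-dibromo-1,1,2,2-tetrachloroethane
Product: 8 1,2,5-tribromo-4-(2-bromophenoxy)-3-methoxybenzene, via benzyne 6 (not isolated), via caesium 2-aryloxyphenyl anion 7 (not isolated)
Conditions: CsF (4 equiv), 18-crown-6 (4 equiv, dried), 5 (3 equiv), THF, 0 °C, 4 (2 equiv) added slowly, then rt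
Reagents that add atoms: 2-(trimethylsilyl)phenyl trifluoromethanesulfonate 4, C[Si](C)(C)c1ccccc1OS(=O)(=O)C(F)(F)F (the C6H4 unit); 1,2-dibromo-1,1,2,2-tetrachloroethane 5, BrC(Cl)(Cl)C(Cl)(Cl)Br (one Br)
Why: Proposed new method: attack of fluoride on silicon in 4 triggers 1,2-elimination of triflate and releases benzyne 6, 3 bonds through oxygen to one alkyne carbon (C1'–O) and parks the negative charge on the neighbouring C2' (7), and this carbanion abstracts a bromine atom from 5 (C2'–Br) while the residual bromotetrachloroethyl anion collapses to tetrachloroethylene and bromide, so that the spent donor is aprotic. The closest known reaction types are the fluoride-triggered three-component amination–halogenation of arynes with polyhalomethanes as halogen donors and the O-arylation of hindered phenols with silylaryl triflates, whereas the pairing of a phenoxide with a bromine electrophile across an aryne in one operation is the untested element. No ring is closed and no stereocentre is created. O- over C-arylation and inertness of ring A towards 5 are required, and both should follow from the substituents on C2 (OMe), C4 (Br) and C6 (Br) of the electron-poor phenoxide, which leave no open ortho or para carbon. Bromine capture must be faster than protonation of 7, which is addressed by the preformed dry salt, a medium without O–H or acidic C–H bonds, and an excess of 5 present from the start while 4 is fed in slowly. The two carbons of the triple bond in 6 are equivalent, so no regiochemical question arises, and the surplus of 4 and 5 covers the share of 6 intercepted by bromide or fluoride.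

Step 4
Reactants: 8 1,2,5-tribromo-4-(2-bromophenoxy)-3-methoxybenzene
Product: 10 2,3,5-tribromo-6-(2-bromophenoxy)phenol, via aryloxydibromoborane 9 (not isolated)
Conditions: BBr3 (3 equiv), CH2Cl2, −78 °C to rt; then H2O, 0 °C
Reagents that add atoms: none
Why: In this Lewis-acid ether cleavage boron binds the methoxy oxygen and bromide displaces the aryloxyborane from the methyl carbon in an SN2 step, a path closed to the diaryl ether oxygen (two sp2 carbons) and harmless to aryl bromides, as is standard for converting methoxylated into hydroxylated polybrominated diphenyl ethers.

Compound list
1 | 3-bromo-2-methoxyphenol | COc1c(O)cccc1Br | starting material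
2 | 3,4,6-tribromo-2-methoxyphenol | COc1c(O)c(Br)cc(Br)c1Br | intermediate
3 | caesium 3,4,6-tribromo-2-methoxyphenoxide | COc1c([O-])c(Br)cc(Br)c1Br.[Cs+] | intermediate
4 | 2-(trimethylsilyl)phenyl trifluoromethanesulfonate | C[Si](C)(C)c1ccccc1OS(=O)(=O)C(F)(F)F | starting material
5 | 1,2-dibromo-1,1,2,2-tetrachloroethane | BrC(Cl)(Cl)C(Cl)(Cl)Br | starting material
6 | benzyne (not isolated) | C1#CC=CC=C1 | intermediate
7 | caesium 2-(3,4,6-tribromo-2-methoxyphenoxy)phenyl anion (not isolated) | COc1c(Oc2cccc[c-]2)c(Br)cc(Br)c1Br.[Cs+] | intermediate
8 | 1,2,5-tribromo-4-(2-bromophenoxy)-3-methoxybenzene | COc1c(Oc2ccccc2Br)c(Br)cc(Br)c1Br | intermediate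
9 | dibromo[2,3,5-tribromo-6-(2-bromophenoxy)phenoxy]borane (not isolated) | BrB(Br)Oc1c(Br)c(Br)cc(Br)c1Oc1ccccc1Br | intermediate
10 | 2,3,5-tribromo-6-(2-bromophenoxy)phenol (CNP0151065.0) | Oc1c(Br)c(Br)cc(Br)c1Oc1ccccc1Br | target

Total step count: 4
Longest linear sequence: 4 steps (1 → 2 → 3 → 8 → 10)

Steps most likely to fail

Step 3 (proposed new method). Several processes could undermine it:
- The aryl anion may be protonated before it meets the bromine donor.
- The anion may exchange halogen with the bromines of ring A and scramble the substitution pattern.
- Benzyne may be consumed by bromide, fluoride or the oxygen of the ether solvent.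
- The hindered, electron-poor phenoxide may add too slowly.

The fallback gives up the aryne and transfers an intact 2-bromophenyl group from trivalent iodine. This is the known metal-free O-arylation of phenoxides with diaryliodonium salts, long used for methoxylated polybrominated diphenyl ethers. Commercial 1-bromo-2-iodobenzene would be oxidised with mCPBA and TsOH·H2O in MeCN to 1-bromo-2-[hydroxy(tosyloxy)-λ3-iodanyl]benzene F1. In the same pot F1 condenses with 1,3,5-trimethoxybenzene to (2-bromophenyl)(2,4,6-trimethoxyphenyl)iodonium tosylate F2. Warming F2 with the caesium phenoxide in toluene or MeCN should give the ether by ligand coupling at iodine. The electron-rich trimethoxyphenyl group stays on iodine and the electron-poorer, ortho-substituted 2-bromophenyl group migrates to oxygen. This fallback sets out from 3 and comes back to the route at 8.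

Step 2. The hygroscopic salt may retain water or methanol, which would feed protons to the aryl anion of the next step. The fallback avoids hydroxide and protic solvent altogether. Phenol 2 would be silylated with hexamethyldisilazane in refluxing toluene to give (3,4,6-tribromo-2-methoxyphenoxy)trimethylsilane F3, a neutral compound that can be purified and dried by ordinary means. One further equivalent of anhydrous CsF in the flask of step 3 then cleaves the O–Si bond (known fluoride unmasking of aryl silyl ethers). This releases the phenoxide in situ together with an aprotic, volatile silyl fluoride only. This fallback sets out from 2 and comes back to the route at 3, formed in the flask of step 3.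

Step 1. Positional control may be lost through attack para to the methoxy group, or a third bromination may occur when both halogens are introduced in one pot under substrate control. The fallback replaces this by two reagent-controlled monobrominations with purification in between. Bu4NBr3 in CH2Cl2–MeOH, a bulky para-selective tribromide, should give 3,4-dibromo-2-methoxyphenol F4. NBS with catalytic diisopropylamine in CH2Cl2 at 0 °C then delivers bromine ortho to the OH through an N-bromoamine hydrogen-bonded to the phenol. This fallback sets out from 1 and comes back to the route at 2.

Further compounds
F1 | step 3 | 1-bromo-2-[hydroxy(tosyloxy)-λ3-iodanyl]benzene | OI(OS(=O)(=O)c1ccc(C)cc1)c1ccccc1Br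
F2 | step 3 | (2-bromophenyl)(2,4,6-trimethoxyphenyl)iodonium tosylate | COc1cc(OC)c([I+]c2ccccc2Br)c(OC)c1.Cc1ccc(cc1)S(=O)(=O)[O-]
F3 | step 2 | (3,4,6-tribromo-2-methoxyphenoxy)trimethylsilane | COc1c(O[Si](C)(C)C)c(Br)cc(Br)c1Br
F4 | step 1 | 3,4-dibromo-2-methoxyphenol | COc1c(O)ccc(Br)c1Br
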